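Assumptions: the locants C1–C10 and C13 used below are defined as C10 = methyl-bearing ring-fusion carbon, C1 = acetoxy carbon, C2/C3 = epoxide carbons (C3 carries the methyl), C6 = ring-fusion CH, C7 = side-chain carbon, C13 = first side-chain carbon. In this numbering the target SMILES is the (1S,2S,3R,6S,7R,10S) isomer. TBS = tert-butyldimethylsilyl. Compounds 17 and 24 are bought as such.

**Retrosynthetic overview**
1. Target 25 ⇐ Heck coupling of vinyl iodide 23 with 24 (C14–C15 bond); the acetate and the syn epoxide ⇐ hydroxyl-directed epoxidation of cycloheptenol 21.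
2. Seven-membered ring (formed second) ⇐ ring-closing metathesis of diene 20 at C2=C3.
3. Both arms of 20 ⇐ ester 9: isopropenyl → methyl ketone → alkyne → (E)-vinyl iodide; ester → CH2OTf → methallyl coupling.
4. Five-membered ring (formed first) ⇐ Wolff ring contraction of a carvone-derived 2-diazocyclohexanone; the carvone carbonyl carbon becomes C5.
5. C1 and C10 ⇐ reductive aldol of (R)-carvone with acrolein; C7 comes from carvone; the oxirane is the last ring.

**Route**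

Step 1
Reactants: 1 (R)-(−)-carvone; 2 acrolein
Product: 4 (2R,5R)-2-[(1R)-1-hydroxyprop-2-en-1-yl]-2-methyl-5-(prop-1-en-2-yl)cyclohexan-1-one, via lithium enolate 3 (not isolated)
Conditions: LiBH(s-Bu)3 (1.05 equiv), THF, −78 °C; then 2 (1.5 equiv), −78 °C; AcOH quench at −78 °C; chromatography
Reagents that add atoms: none
Why: Conjugate hydride delivery gives the tetrasubstituted enolate regiospecifically, and the reductive aldol then adds acrolein 1,2 by axial attack cis to the equatorial isopropenyl group (sets C10) through a Zimmerman–Traxler chair with the vinyl group equatorial and the enolate methyl cis to oxygen (sets C1, hydroxyl syn to methyl in the zigzag).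

Step 2
Reactants: 4 (2R,5R)-2-[(1R)-1-hydroxyprop-2-en-1-yl]-2-methyl-5-(prop-1-en-2-yl)cyclohexan-1-one
Product: 5 (2R,5R)-2-[(1R)-1-(TBS-oxy)prop-2-en-1-yl]-2-methyl-5-(prop-1-en-2-yl)cyclohexan-1-one
Conditions: TBSOTf, 2,6-lutidine, CH2Cl2, −78 → 0 °C
Reagents that add atoms: tert-butyldimethylsilyl trifluoromethanesulfonate, CC(C)(C)[Si](C)(C)OS(=O)(=O)C(F)(F)F
Why: Silylation of the hindered secondary alcohol with the silyl triflate blocks retro-aldol cleavage in the basic steps that follow, and no stereocenter is touched.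

Step 3
Reactants: 5 (2R,5R)-2-[(1R)-1-(TBS-oxy)prop-2-en-1-yl]-2-methyl-5-(prop-1-en-2-yl)cyclohexan-1-one
Product: 7 (2R,5S)-6-diazo-2-[(1R)-1-(TBS-oxy)prop-2-en-1-yl]-2-methyl-5-(prop-1-en-2-yl)cyclohexan-1-one, via trifluoroacetyl ketone 6 (not isolated)
Conditions: LiN(SiMe3)2, THF, −78 °C; CF3CO2CH2CF3, −78 °C; aq HCl wash, crude 6 into MeCN; MsN3, Et3N, H2O (1 equiv), rt
Reagents that add atoms: 2,2,2-trifluoroethyl trifluoroacetate, O=C(OCC(F)(F)F)C(F)(F)F (its CF3CO group is carried only by 6); methanesulfonyl azide, CS(=O)(=O)N=[N+]=[N-] (gives the N2 unit of 7)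
Why: Detrifluoroacetylative (Regitz-type) diazo transfer works on hindered ketones, and the only enolisable position is the CH2 next to C7 because the other α-carbon is quaternary; the change of descriptor at C7 (R to S) is only a CIP priority change.

Step 4
Reactants: 7 (2R,5S)-6-diazo-2-[(1R)-1-(TBS-oxy)prop-2-en-1-yl]-2-methyl-5-(prop-1-en-2-yl)cyclohexan-1-one
Product: 9 methyl (1S,2S,5R)-2-[(1R)-1-(TBS-oxy)prop-2-en-1-yl]-2-methyl-5-(prop-1-en-2-yl)cyclopentane-1-carboxylate, via ketene 8 (not isolated)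
Conditions: hν (350 nm), MeOH, rt; then NaOMe (0.5 equiv), MeOH, 65 °C
Reagents that add atoms: methanol, CO
Why: In the photochemical Wolff rearrangement the quaternary carbon migrates with retention to the carbene carbon and contracts the ring, methanol traps the ketene, and NaOMe then equilibrates the new α-stereocenter C6 to the all-trans ester (trans to both the isopropenyl group and the bulky silyloxyallyl group).

Step 5
Reactants: 9 methyl (1S,2S,5R)-2-[(1R)-1-(TBS-oxy)prop-2-en-1-yl]-2-methyl-5-(prop-1-en-2-yl)cyclopentane-1-carboxylate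
Product: 11 methyl (1S,2S,5R)-5-acetyl-2-[(1R)-1-(TBS-oxy)prop-2-en-1-yl]-2-methylcyclopentane-1-carboxylate, via epoxide 10 (not isolated)
Conditions: mCPBA (1.05 equiv), CH2Cl2, 0 °C; then H5IO6, THF/H2O, 0 °C → rt
Reagents that add atoms: mCPBA, OOC(=O)c1cccc(Cl)c1 (oxirane oxygen of 10); water, O (carbonyl oxygen of 11 after opening at the tertiary carbon)
Why: Prilezhaev epoxidation picks the electron-rich 1,1-disubstituted alkene over the hindered vinyl group deactivated by its allylic silyl ether, and periodic acid cleaves the epoxide through the diol (Malaprade cleavage) to the methyl ketone, with C7 left in its thermodynamically preferred trans arrangement.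

Step 6
Reactants: 11 methyl (1S,2S,5R)-5-acetyl-2-[(1R)-1-(TBS-oxy)prop-2-en-1-yl]-2-methylcyclopentane-1-carboxylate
Product: 13 methyl (1S,2S,5R)-5-ethynyl-2-[(1R)-1-(TBS-oxy)prop-2-en-1-yl]-2-methylcyclopentane-1-carboxylate, via enol phosphate 12 (not isolated)
Conditions: LiN(i-Pr)2 (1.05 equiv), THF, −78 °C; ClP(O)(OEt)2, −78 → 0 °C; LiN(i-Pr)2 (2.2 equiv), −78 → 0 °C; aq NH4Cl
Reagents that add atoms: diethyl chlorophosphate, CCOP(=O)(Cl)OCC (its atoms are carried only by 12)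
Why: In this Negishi methyl ketone-to-alkyne sequence the kinetic enolate forms at the methyl group and the enol phosphate eliminates to the alkyne, while the ester α-hydrogen, flanked by the quaternary carbon, is not removed at low temperature and a Dieckmann-type closure would need a strained trans-bicyclo[3.3.0] ring.

Step 7
Reactants: 13 methyl (1S,2S,5R)-5-ethynyl-2-[(1R)-1-(TBS-oxy)prop-2-en-1-yl]-2-methylcyclopentane-1-carboxylate
Product: 15 methyl (1S,2S,5R)-2-[(1R)-1-(TBS-oxy)prop-2-en-1-yl]-5-[(1E)-1-iodoprop-1-en-2-yl]-2-methylcyclopentane-1-carboxylate, via alkenylalane 14 (not isolated)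
Conditions: AlMe3 (3 equiv), Cp2ZrCl2 (20 mol %), H2O (1 equiv), CH2Cl2, −23 °C; then iodine, THF, −23 → 0 °C
Reagents that add atoms: trimethylaluminium, C[Al](C)C; iodine, [I][I]
Why: Negishi Cp2ZrCl2-catalysed carboalumination adds methyl and aluminium syn across the terminal alkyne with methyl on the internal carbon, and iodinolysis with retention gives the (E)-vinyl iodide, the water-accelerated low-temperature variant sparing the ester.

Step 8
Reactants: 15 methyl (1S,2S,5R)-2-[(1R)-1-(TBS-oxy)prop-2-en-1-yl]-5-[(1E)-1-iodoprop-1-en-2-yl]-2-methylcyclopentane-1-carboxylate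
Product: 16 [(1S,2S,5R)-2-[(1R)-1-(TBS-oxy)prop-2-en-1-yl]-5-[(1E)-1-iodoprop-1-en-2-yl]-2-methylcyclopentyl]methanol
Conditions: i-Bu2AlH (2.5 equiv), CH2Cl2, −78 → 0 °C; aq potassium sodium tartrate
Reagents that add atoms: none
Why: Hydride reduction of the ester to the primary alcohol leaves the vinyl iodide, the silyl ether and all stereocenters untouched.

Step 9
Reactants: 16 [(1S,2S,5R)-2-[(1R)-1-(TBS-oxy)prop-2-en-1-yl]-5-[(1E)-1-iodoprop-1-en-2-yl]-2-methylcyclopentyl]methanol; 17 2-methylallylmagnesium chloride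
Product: 19 tert-butyl{[(1R)-1-[(1S,2S,3R)-3-[(1E)-1-iodoprop-1-en-2-yl]-1-methyl-2-(3-methylbut-3-en-1-yl)cyclopentyl]prop-2-en-1-yl]oxy}dimethylsilane, via triflate 18 (not isolated)
Conditions: Tf2O, 2,6-lutidine, CH2Cl2, −78 °C; then CH2=C(CH3)CH2MgCl (3 equiv), CuI (10 mol %), THF, −78 → −20 °C
Reagents that add atoms: trifluoromethanesulfonic anhydride, FC(F)(F)S(=O)(=O)OS(=O)(=O)C(F)(F)F (its atoms are carried only by 18)
Why: CuI-catalysed sp3–sp3 cross-coupling of the allylic Grignard reagent with the primary triflate is far faster below −20 °C than any reaction at the trisubstituted vinyl iodide, and it completes the C4–C5 bond without touching a stereocenter.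

Step 10
Reactants: 19 tert-butyl{[(1R)-1-[(1S,2S,3R)-3-[(1E)-1-iodoprop-1-en-2-yl]-1-methyl-2-(3-methylbut-3-en-1-yl)cyclopentyl]prop-2-en-1-yl]oxy}dimethylsilane
Product: 20 (1R)-1-[(1S,2S,3R)-3-[(1E)-1-iodoprop-1-en-2-yl]-1-methyl-2-(3-methylbut-3-en-1-yl)cyclopentyl]prop-2-en-1-ol
Conditions: Bu4NF, THF, 45 °C
Reagents that add atoms: none
Why: Fluoride-mediated desilylation frees the allylic alcohol, which makes the vinyl group less hindered for metathesis and is needed for the directed epoxidation; the vinyl iodide has no vinylic β-hydrogen and cannot eliminate.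

Step 11
Reactants: 20 (1R)-1-[(1S,2S,3R)-3-[(1E)-1-iodoprop-1-en-2-yl]-1-methyl-2-(3-methylbut-3-en-1-yl)cyclopentyl]prop-2-en-1-ol
Product: 21 (1R,3aS,4R,8aS)-1-[(1E)-1-iodoprop-1-en-2-yl]-3a,6-dimethyl-1,2,3,3a,4,7,8,8a-octahydroazulen-4-ol
Conditions: RuCl2(=CHPh)(H2IMes)(PCy3) (second-generation Grubbs catalyst, 10 mol %), 1,4-benzoquinone (20 mol %), toluene (2 mM), 80 °C
Reagents that add atoms: none
Why: Ring-closing metathesis between the vinyl carbinol and the 1,1-disubstituted alkene on trans-disposed neighbouring ring carbons closes the trans-fused cycloheptene with its trisubstituted C2=C3 bond, the hindered vinyl iodide being inert and benzoquinone suppressing alkene isomerisation.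

Step 12
Reactants: 21 (1R,3aS,4R,8aS)-1-[(1E)-1-iodoprop-1-en-2-yl]-3a,6-dimethyl-1,2,3,3a,4,7,8,8a-octahydroazulen-4-ol
Product: 22 (1R,3aS,4S,5S,6R,8aS)-5,6-epoxy-1-[(1E)-1-iodoprop-1-en-2-yl]-3a,6-dimethyldecahydroazulen-4-ol
Conditions: VO(acac)2 (5 mol %), t-BuOOH (1.5 equiv), CH2Cl2, 0 °C → rt
Reagents that add atoms: tert-butyl hydroperoxide, CC(C)(C)OO
Why: In this hydroxyl-directed (Sharpless–Michaelson) epoxidation the C1 alkoxide bound to the VO(acac)2-derived catalyst delivers oxygen to the alkene face syn to the hydroxyl, which is also the face anti to the angular methyl, setting C2 and C3 as the cis epoxy alcohol while the undirected, electron-poor vinyl iodide is left alone.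

Step 13
Reactants: 22 (1R,3aS,4S,5S,6R,8aS)-5,6-epoxy-1-[(1E)-1-iodoprop-1-en-2-yl]-3a,6-dimethyldecahydroazulen-4-ol
Product: 23 (1R,3aS,4S,5S,6R,8aS)-5,6-epoxy-1-[(1E)-1-iodoprop-1-en-2-yl]-3a,6-dimethyldecahydroazulen-4-yl acetate
Conditions: Ac2O, Et3N, DMAP (cat.), CH2Cl2, rt
Reagents that add atoms: acetic anhydride, CC(=O)OC(C)=O
Why: DMAP-catalysed acylation of the only hydroxyl group proceeds with retention at C1 and does not open the epoxide.

Step 14
Reactants: 23 (1R,3aS,4S,5S,6R,8aS)-5,6-epoxy-1-[(1E)-1-iodoprop-1-en-2-yl]-3a,6-dimethyldecahydroazulen-4-yl acetate; 24 2-methylbut-3-en-2-ol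
Product: 25 (1R,3aS,4S,5S,6R,8aS)-5,6-epoxy-1-[(2E,4E)-6-hydroxy-6-methylhepta-2,4-dien-2-yl]-3a,6-dimethyldecahydroazulen-4-yl acetate (target)
Conditions: Pd(OAc)2 (10 mol %), Ag2CO3 (1.5 equiv), 24 (5 equiv), DMF, 50 °C
Reagents that add atoms: none
Why: In this Mizoroki–Heck reaction the vinyl iodide reacts with retention of its E geometry, insertion occurs at the terminal carbon of 24, and β-hydride elimination can only take place toward the new CH2 because the carbinol carbon has no hydrogen, giving the (E,E)-dienol under mild, nearly neutral conditions that spare acetate and epoxide.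

**Compound list**
1 | (R)-(−)-carvone | CC1=CC[C@@H](C(C)=C)CC1=O | starting material
2 | acrolein | C=CC=O | starting material
3 | lithium (5R)-2-methyl-5-(prop-1-en-2-yl)cyclohex-1-en-1-olate | CC1=C(O[Li])C[C@H](C(C)=C)CC1 | intermediate
4 | (2R,5R)-2-[(1R)-1-hydroxyprop-2-en-1-yl]-2-methyl-5-(prop-1-en-2-yl)cyclohexan-1-one | C=C[C@@H](O)[C@@]1(C)CC[C@@H](C(C)=C)CC1=O | intermediate
5 | (2R,5R)-2-[(1R)-1-[(tert-butyldimethylsilyl)oxy]prop-2-en-1-yl]-2-methyl-5-(prop-1-en-2-yl)cyclohexan-1-one | C=C[C@@H](O[Si](C)(C)C(C)(C)C)[C@@]1(C)CC[C@@H](C(C)=C)CC1=O | intermediate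
6 | (2R,5R)-2-[(1R)-1-[(tert-butyldimethylsilyl)oxy]prop-2-en-1-yl]-2-methyl-5-(prop-1-en-2-yl)-6-(trifluoroacetyl)cyclohexan-1-one (C6 unassigned, largely enolised) | C=C[C@@H](O[Si](C)(C)C(C)(C)C)[C@@]1(C)CC[C@@H](C(C)=C)C(C(=O)C(F)(F)F)C1=O | intermediate
7 | (2R,5S)-6-diazo-2-[(1R)-1-[(tert-butyldimethylsilyl)oxy]prop-2-en-1-yl]-2-methyl-5-(prop-1-en-2-yl)cyclohexan-1-one | C=C[C@@H](O[Si](C)(C)C(C)(C)C)[C@@]1(C)CC[C@@H](C(C)=C)C(=[N+]=[N-])C1=O | intermediate
8 | [(2S,5S)-2-[(1R)-1-[(tert-butyldimethylsilyl)oxy]prop-2-en-1-yl]-2-methyl-5-(prop-1-en-2-yl)cyclopentylidene]methanone (ketene) | C=C[C@@H](O[Si](C)(C)C(C)(C)C)[C@@]1(C)CC[C@@H](C(C)=C)C1=C=O | intermediate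
9 | methyl (1S,2S,5R)-2-[(1R)-1-[(tert-butyldimethylsilyl)oxy]prop-2-en-1-yl]-2-methyl-5-(prop-1-en-2-yl)cyclopentane-1-carboxylate | C=C[C@@H](O[Si](C)(C)C(C)(C)C)[C@@]1(C)CC[C@@H](C(C)=C)[C@@H]1C(=O)OC | intermediate
10 | methyl (1S,2S,5R)-2-[(1R)-1-[(tert-butyldimethylsilyl)oxy]prop-2-en-1-yl]-2-methyl-5-(2-methyloxiran-2-yl)cyclopentane-1-carboxylate (both oxirane epimers) | C=C[C@@H](O[Si](C)(C)C(C)(C)C)[C@@]1(C)CC[C@@H](C2(C)CO2)[C@@H]1C(=O)OC | intermediate
11 | methyl (1S,2S,5R)-5-acetyl-2-[(1R)-1-[(tert-butyldimethylsilyl)oxy]prop-2-en-1-yl]-2-methylcyclopentane-1-carboxylate | C=C[C@@H](O[Si](C)(C)C(C)(C)C)[C@@]1(C)CC[C@@H](C(C)=O)[C@@H]1C(=O)OC | intermediate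
12 | methyl (1S,2S,5R)-2-[(1R)-1-[(tert-butyldimethylsilyl)oxy]prop-2-en-1-yl]-5-{1-[(diethoxyphosphoryl)oxy]ethenyl}-2-methylcyclopentane-1-carboxylate | C=C[C@@H](O[Si](C)(C)C(C)(C)C)[C@@]1(C)CC[C@@H](C(=C)OP(=O)(OCC)OCC)[C@@H]1C(=O)OC | intermediate
13 | methyl (1S,2S,5R)-2-[(1R)-1-[(tert-butyldimethylsilyl)oxy]prop-2-en-1-yl]-5-ethynyl-2-methylcyclopentane-1-carboxylate | C=C[C@@H](O[Si](C)(C)C(C)(C)C)[C@@]1(C)CC[C@@H](C#C)[C@@H]1C(=O)OC | intermediate
14 | methyl (1S,2S,5R)-2-[(1R)-1-[(tert-butyldimethylsilyl)oxy]prop-2-en-1-yl]-5-[(1E)-1-(dimethylalumanyl)prop-1-en-2-yl]-2-methylcyclopentane-1-carboxylate | C=C[C@@H](O[Si](C)(C)C(C)(C)C)[C@@]1(C)CC[C@@H](/C(C)=C/[Al](C)C)[C@@H]1C(=O)OC | intermediate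
15 | methyl (1S,2S,5R)-2-[(1R)-1-[(tert-butyldimethylsilyl)oxy]prop-2-en-1-yl]-5-[(1E)-1-iodoprop-1-en-2-yl]-2-methylcyclopentane-1-carboxylate | C=C[C@@H](O[Si](C)(C)C(C)(C)C)[C@@]1(C)CC[C@@H](/C(C)=C/I)[C@@H]1C(=O)OC | intermediate
16 | [(1S,2S,5R)-2-[(1R)-1-[(tert-butyldimethylsilyl)oxy]prop-2-en-1-yl]-5-[(1E)-1-iodoprop-1-en-2-yl]-2-methylcyclopentyl]methanol | C=C[C@@H](O[Si](C)(C)C(C)(C)C)[C@@]1(C)CC[C@@H](/C(C)=C/I)[C@@H]1CO | intermediate
17 | 2-methylallylmagnesium chloride (THF solution) | C=C(C)C[Mg]Cl | starting material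
18 | [(1S,2S,5R)-2-[(1R)-1-[(tert-butyldimethylsilyl)oxy]prop-2-en-1-yl]-5-[(1E)-1-iodoprop-1-en-2-yl]-2-methylcyclopentyl]methyl trifluoromethanesulfonate | C=C[C@@H](O[Si](C)(C)C(C)(C)C)[C@@]1(C)CC[C@@H](/C(C)=C/I)[C@@H]1COS(=O)(=O)C(F)(F)F | intermediate
19 | tert-butyl{[(1R)-1-[(1S,2S,3R)-3-[(1E)-1-iodoprop-1-en-2-yl]-1-methyl-2-(3-methylbut-3-en-1-yl)cyclopentyl]prop-2-en-1-yl]oxy}dimethylsilane | C=C[C@@H](O[Si](C)(C)C(C)(C)C)[C@@]1(C)CC[C@@H](/C(C)=C/I)[C@@H]1CCC(C)=C | intermediate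
20 | (1R)-1-[(1S,2S,3R)-3-[(1E)-1-iodoprop-1-en-2-yl]-1-methyl-2-(3-methylbut-3-en-1-yl)cyclopentyl]prop-2-en-1-ol | C=C[C@@H](O)[C@@]1(C)CC[C@@H](/C(C)=C/I)[C@@H]1CCC(C)=C | intermediate
21 | (1R,3aS,4R,8aS)-1-[(1E)-1-iodoprop-1-en-2-yl]-3a,6-dimethyl-1,2,3,3a,4,7,8,8a-octahydroazulen-4-ol | O[C@@H]1C=C(C)CC[C@H]2[C@H](/C(C)=C/I)CC[C@]12C | intermediate
22 | (1R,3aS,4S,5S,6R,8aS)-5,6-epoxy-1-[(1E)-1-iodoprop-1-en-2-yl]-3a,6-dimethyldecahydroazulen-4-ol | O[C@@H]1[C@@H]2O[C@]2(C)CC[C@H]2[C@H](/C(C)=C/I)CC[C@]12C | intermediate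
23 | (1R,3aS,4S,5S,6R,8aS)-5,6-epoxy-1-[(1E)-1-iodoprop-1-en-2-yl]-3a,6-dimethyldecahydroazulen-4-yl acetate | CC(=O)O[C@@H]1[C@@H]2O[C@]2(C)CC[C@H]2[C@H](/C(C)=C/I)CC[C@]12C | intermediate
24 | 2-methylbut-3-en-2-ol | C=CC(C)(C)O | starting material
25 | (1R,3aS,4S,5S,6R,8aS)-5,6-epoxy-1-[(2E,4E)-6-hydroxy-6-methylhepta-2,4-dien-2-yl]-3a,6-dimethyldecahydroazulen-4-yl acetate (CNP0265175.2) | CC(=O)O[C@@H]1[C@@H]2O[C@]2(C)CC[C@H]2[C@H](/C(C)=C/C=C/C(C)(C)O)CC[C@]12C | target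

**Totals**
Total step count: 14. Longest linear sequence: 14 steps, from (R)-carvone 1.

**Three steps most likely to fail, with fallbacks**

Step 1 (reductive aldol; carbinol configuration and C10 facial selectivity rest on transition-state arguments). The fallback sets out from 1 and comes back at 4. The reductive aldol of 1 with 2 is run without regard to the carbinol configuration, which gives 4 together with its carbinol epimer (2R,5R)-2-[(1S)-1-hydroxyprop-2-en-1-yl]-2-methyl-5-(prop-1-en-2-yl)cyclohexan-1-one F1. Dess–Martin oxidation of the mixture converges both epimers on the non-enolisable enedione (2S,5R)-2-methyl-2-(prop-2-enoyl)-5-(prop-1-en-2-yl)cyclohexan-1-one F2. Its conjugated carbonyl is then reduced under reagent control with (S)-2-methyl-CBS-oxazaborolidine and catecholborane at −78 °C (quaternary carbon as the large group), which returns 4; the carbinol is thus set by the reductant and not by the aldol transition state.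

Step 11 (ring-closing metathesis to a trisubstituted cycloheptene next to a quaternary centre). The fallback sets out from 19 (so it bypasses 20) and comes back at 21; it replaces alkene–alkene metathesis by a carbonyl olefination. Treating 19 with mCPBA, which again selects the 1,1-disubstituted alkene, gives tert-butyl{[(1R)-1-[(1S,2S,3R)-3-[(1E)-1-iodoprop-1-en-2-yl]-1-methyl-2-[2-(2-methyloxiran-2-yl)ethyl]cyclopentyl]prop-2-en-1-yl]oxy}dimethylsilane F3. Periodic acid cleaves this to 4-[(1S,2S,5R)-2-[(1R)-1-[(tert-butyldimethylsilyl)oxy]prop-2-en-1-yl]-5-[(1E)-1-iodoprop-1-en-2-yl]-2-methylcyclopentyl]butan-2-one F4. One equivalent of Mo(=CHCMe2Ph)(=N-2,6-i-Pr2C6H3)[OCMe(CF3)2]2 in benzene at rt first exchanges onto the vinyl group and then olefinates the ketone intramolecularly, closing C2=C3 to give tert-butyl{[(1R,3aS,4R,8aS)-1-[(1E)-1-iodoprop-1-en-2-yl]-3a,6-dimethyl-1,2,3,3a,4,7,8,8a-octahydroazulen-4-yl]oxy}dimethylsilane F5. Bu4NF in THF at 45 °C then gives 21.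

Step 14 (Heck reaction as the last step on an epoxy acetate; risk of diene isomerisation or low conversion). The fallback sets out from 23 and comes back at 25; it uses a preformed vinyl metal partner. Hydrostannylation of commercial 2-methylbut-3-yn-2-ol with Bu3SnH and PdCl2(PPh3)2 (cat.) in THF gives (E)-2-methyl-4-(tributylstannyl)but-3-en-2-ol F6. Stille coupling of F6 with 23 using Pd2(dba)3 (5 mol %) and AsPh3 in DMF at rt, under neutral conditions and with retention at both alkenes, gives 25.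

Further compounds
F1 | step 1 | (2R,5R)-2-[(1S)-1-hydroxyprop-2-en-1-yl]-2-methyl-5-(prop-1-en-2-yl)cyclohexan-1-one | C=C[C@H](O)[C@@]1(C)CC[C@@H](C(C)=C)CC1=O
F2 | step 1 | (2S,5R)-2-methyl-2-(prop-2-enoyl)-5-(prop-1-en-2-yl)cyclohexan-1-one | C=CC(=O)[C@@]1(C)CC[C@@H](C(C)=C)CC1=O
F3 | step 11 | tert-butyl{[(1R)-1-[(1S,2S,3R)-3-[(1E)-1-iodoprop-1-en-2-yl]-1-methyl-2-[2-(2-methyloxiran-2-yl)ethyl]cyclopentyl]prop-2-en-1-yl]oxy}dimethylsilane | C=C[C@@H](O[Si](C)(C)C(C)(C)C)[C@@]1(C)CC[C@@H](/C(C)=C/I)[C@@H]1CCC2(C)CO2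
F4 | step 11 | 4-[(1S,2S,5R)-2-[(1R)-1-[(tert-butyldimethylsilyl)oxy]prop-2-en-1-yl]-5-[(1E)-1-iodoprop-1-en-2-yl]-2-methylcyclopentyl]butan-2-one | C=C[C@@H](O[Si](C)(C)C(C)(C)C)[C@@]1(C)CC[C@@H](/C(C)=C/I)[C@@H]1CCC(C)=O
F5 | step 11 | tert-butyl{[(1R,3aS,4R,8aS)-1-[(1E)-1-iodoprop-1-en-2-yl]-3a,6-dimethyl-1,2,3,3a,4,7,8,8a-octahydroazulen-4-yl]oxy}dimethylsilane | CC(C)(C)[Si](C)(C)O[C@@H]1C=C(C)CC[C@H]2[C@H](/C(C)=C/I)CC[C@]12C
F6 | step 14 | (E)-2-methyl-4-(tributylstannyl)but-3-en-2-ol | CC(C)(O)/C=C/[Sn](CCCC)(CCCC)CCCC
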